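## Retrosynthetic overview

1. Target ⇒ its benzyl ether at the 5-CH2OH group (hydrogenolysis last). The one ring, the tetronic acid lactone, is closed second to last by Dieckmann cyclization (ring bond C3–C4) of an acyclic β-keto ester of an (S)-glycerate.
2. β-Keto ester ⇒ intermolecular decarboxylative Claisen condensation: imidazolide of (S)-14-methylhexadecanoic acid (fragment 1) plus the magnesium enolate of a glycerate hydrogen malonate (fragment 2). This forms the acyl carbon–C3 bond and joins the two fragments.
3. Fragment 1 ⇒ copper-catalysed sp3–sp3 coupling of (S)-2-methylbutylmagnesium bromide with 12-bromododecanoic acid; the C14 stereocentre comes from (S)-2-methylbutan-1-ol.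
4. Fragment 2 ⇒ O-benzyl-(S)-serine: diazotization with retention, methyl ester, ring opening of Meldrum's acid; the C5 stereocentre comes from serine.
5. Ring order: only one ring, formed after the fragment union.

Assumption: the target is treated as the enol tautomer written in its SMILES; 3-acyltetronic acids equilibrate between enol forms, which touches neither stereocentre.

## Route

Step 1
Reactants: 1 (S)-2-methylbutan-1-ol
Product: 2 (S)-1-bromo-2-methylbutane
Conditions: PPh3, N-bromosuccinimide, CH2Cl2, 0 °C to rt; distil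
Reagents that add atoms: N-bromosuccinimide, O=C1CCC(=O)N1Br
Why: Appel-type bromination displaces the activated primary oxygen by SN2, so no cation forms and the neighbouring stereocentre carried in from 1 is untouched.

Step 2
Reactants: 2 (S)-1-bromo-2-methylbutane; 3 12-bromododecanoic acid
Product: 6 (14S)-14-methylhexadecanoic acid, via (S)-2-methylbutylmagnesium bromide 4 (not isolated), via chloromagnesium 12-bromododecanoate 5 (not isolated)
Conditions: 2, Mg, cat. I2, THF, 45 °C; separately 3, CH3MgCl (1.0 equiv), THF, −20 °C; add 4 (1.4 equiv), Li2CuCl4 (3 mol%), −20 to 0 °C; dil. HCl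
Reagents that add atoms: none
Why: Kochi-type copper-catalysed cross-coupling of a primary alkyl Grignard reagent with a primary alkyl bromide, run on the pre-formed magnesium carboxylate so the acid proton does not interfere; the stereocentre sits β to the carbon–magnesium bond and cannot epimerize.

Step 3
Reactants: 7 O-benzyl-(S)-serine, (2S)-2-amino-3-(benzyloxy)propanoic acid
Product: 10 (2S)-3-(benzyloxy)-2-hydroxypropanoic acid, via diazonium carboxylate 8 (not isolated), via α-lactone 9 (not isolated)
Conditions: NaNO2, dil. aq. H2SO4, 0 °C to rt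
Reagents that add atoms: water, O
Why: Diazotization of the α-amino acid followed by double inversion (carboxylate displaces N2 to the α-lactone, water reopens it) gives net retention, so the (S) centre of serine becomes the (S) centre of the hydroxy acid.

Step 4
Reactants: 10 (2S)-3-(benzyloxy)-2-hydroxypropanoic acid
Product: 11 methyl (2S)-3-(benzyloxy)-2-hydroxypropanoate
Conditions: MeOH, cat. H2SO4, reflux
Reagents that add atoms: methanol, CO
Why: Fischer esterification under acid catalysis leaves the benzyl ether and the stereocentre alone.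

Step 5
Reactants: 11 methyl (2S)-3-(benzyloxy)-2-hydroxypropanoate; 12 Meldrum's acid (2,2-dimethyl-1,3-dioxane-4,6-dione)
Product: 13 3-{[(2S)-3-(benzyloxy)-1-methoxy-1-oxopropan-2-yl]oxy}-3-oxopropanoic acid
Conditions: toluene, 90 °C, 5 h
Reagents that add atoms: none
Why: Alcoholysis of Meldrum's acid (acyl substitution with ring opening) by the secondary alcohol expels acetone and gives the malonic half-ester in one operation without base, so the stereocentre is untouched.

Step 6
Reactants: 6 (14S)-14-methylhexadecanoic acid; 13 3-{[(2S)-3-(benzyloxy)-1-methoxy-1-oxopropan-2-yl]oxy}-3-oxopropanoic acid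
Product: 17 methyl (2S)-3-(benzyloxy)-2-{[(16S)-16-methyl-3-oxooctadecanoyl]oxy}propanoate, via acyl imidazolide 14 (not isolated), via magnesium enolate 15 (not isolated), via acylmalonic acid 16 (not isolated)
Conditions: 6, 1,1'-carbonyldiimidazole (1.05 equiv), THF, rt, 2 h; separately 13 (1.5 equiv), MgCl2 (1.5 equiv), Et3N (3 equiv), MeCN, rt, 2 h; combine, rt, 16 h; dil. HCl
Reagents that add atoms: none
Why: Masamune–Brooks decarboxylative crossed Claisen condensation, in which the chelated magnesium malonate enolate is acylated at carbon by the acyl imidazolide and loss of CO2 makes the bond formation irreversible; no new stereocentre forms and the mild amine base leaves both existing ones alone.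

Step 7
Reactants: 17 methyl (2S)-3-(benzyloxy)-2-{[(16S)-16-methyl-3-oxooctadecanoyl]oxy}propanoate
Product: 18 (5S)-5-[(benzyloxy)methyl]-4-hydroxy-3-[(14S)-14-methylhexadecanoyl]furan-2(5H)-one
Conditions: Bu4NF (2.5 equiv), THF, 0 °C to rt, 2 h; dil. HCl
Reagents that add atoms: none
Why: Fluoride-mediated Dieckmann (intramolecular Claisen) cyclization, a 5-exo attack of the β-keto ester enolate on the adjacent methyl ester, gives the product as its stabilised tetronate anion, which protects the serine-derived C5 centre from deprotonation.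

Step 8
Reactants: 18 (5S)-5-[(benzyloxy)methyl]-4-hydroxy-3-[(14S)-14-methylhexadecanoyl]furan-2(5H)-one
Product: 19 (5S)-4-hydroxy-5-(hydroxymethyl)-3-[(14S)-14-methylhexadecanoyl]furan-2(5H)-one
Conditions: H2 (1 atm), 10% Pd on carbon, EtOAc, rt
Reagents that add atoms: none
Why: Catalytic hydrogenolysis cleaves the primary benzyl ether under neutral conditions, where the saturated chain, the enolised tricarbonyl unit and both stereocentres are not affected.

## Compound list

1 | (S)-2-methylbutan-1-ol | CC[C@H](C)CO | starting material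
2 | (S)-1-bromo-2-methylbutane | CC[C@H](C)CBr | intermediate
3 | 12-bromododecanoic acid | OC(=O)CCCCCCCCCCCBr | starting material
4 | (S)-2-methylbutylmagnesium bromide | CC[C@H](C)C[Mg]Br | intermediate
5 | chloromagnesium 12-bromododecanoate | BrCCCCCCCCCCCC(=O)O[Mg]Cl | intermediate
6 | (14S)-14-methylhexadecanoic acid | CC[C@H](C)CCCCCCCCCCCCC(=O)O | intermediate
7 | O-benzyl-(S)-serine, (2S)-2-amino-3-(benzyloxy)propanoic acid | N[C@@H](COCc1ccccc1)C(=O)O | starting material
8 | (2S)-3-(benzyloxy)-2-diazoniopropanoate (diazonium carboxylate) | N#[N+][C@@H](COCc1ccccc1)C(=O)[O-] | intermediate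
9 | (3R)-3-[(benzyloxy)methyl]oxiran-2-one (α-lactone) | O1[C@H](COCc2ccccc2)C1=O | intermediate
10 | (2S)-3-(benzyloxy)-2-hydroxypropanoic acid | O[C@@H](COCc1ccccc1)C(=O)O | intermediate
11 | methyl (2S)-3-(benzyloxy)-2-hydroxypropanoate | COC(=O)[C@H](COCc1ccccc1)O | intermediate
12 | Meldrum's acid, 2,2-dimethyl-1,3-dioxane-4,6-dione | CC1(C)OC(=O)CC(=O)O1 | starting material
13 | 3-{[(2S)-3-(benzyloxy)-1-methoxy-1-oxopropan-2-yl]oxy}-3-oxopropanoic acid | COC(=O)[C@H](COCc1ccccc1)OC(=O)CC(=O)O | intermediate
14 | 1-[(14S)-14-methylhexadecanoyl]-1H-imidazole (acyl imidazolide) | CC[C@H](C)CCCCCCCCCCCCC(=O)n1ccnc1 | intermediate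
15 | magnesium enolate carboxylate of 13 | COC(=O)[C@H](COCc1ccccc1)OC(=O)[CH-]C(=O)[O-].[Mg+2] | intermediate
16 | (16S)-2-({[(2S)-3-(benzyloxy)-1-methoxy-1-oxopropan-2-yl]oxy}carbonyl)-16-methyl-3-oxooctadecanoic acid (acylmalonic acid, C2 unassigned) | CC[C@H](C)CCCCCCCCCCCCC(=O)C(C(=O)O)C(=O)O[C@@H](COCc1ccccc1)C(=O)OC | intermediate
17 | methyl (2S)-3-(benzyloxy)-2-{[(16S)-16-methyl-3-oxooctadecanoyl]oxy}propanoate | CC[C@H](C)CCCCCCCCCCCCC(=O)CC(=O)O[C@@H](COCc1ccccc1)C(=O)OC | intermediate
18 | (5S)-5-[(benzyloxy)methyl]-4-hydroxy-3-[(14S)-14-methylhexadecanoyl]furan-2(5H)-one | CC[C@H](C)CCCCCCCCCCCCC(=O)C1=C(O)[C@H](COCc2ccccc2)OC1=O | intermediate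
19 | (5S)-4-hydroxy-5-(hydroxymethyl)-3-[(14S)-14-methylhexadecanoyl]furan-2(5H)-one | CC[C@H](C)CCCCCCCCCCCCC(=O)C1=C(O)[C@H](CO)OC1=O | target

## Step count and risks

Total step count: 8. Longest linear sequence: 6 steps (steps 3, 4, 5, 6, 7, 8 from compound 7); the other branch (steps 1 and 2) joins at step 6.

Three steps most likely to fail:

Step 2 (copper-catalysed coupling in the presence of a carboxylate). The coupling may stall, and unreacted bromo acid 3 is hard to separate from acid 6. The fallback sets out from bromide 2 and comes back at acid 6. Grignard reagent 4, made from 2 as before, is coupled (Li2CuCl4 cat., THF, −10 °C) with a threefold excess of 1,10-dibromodecane to give (S)-1-bromo-12-methyltetradecane F1, which is distilled from the excess dibromide. A malonic ester synthesis then adds the last two carbons: alkylation of diethyl malonate with F1 (NaOEt, EtOH, reflux) gives diethyl 2-[(12S)-12-methyltetradecyl]propanedioate F2, saponification (KOH, aq. EtOH, then dil. HCl) gives 2-[(12S)-12-methyltetradecyl]propanedioic acid F3, and heating F3 neat at 150 °C loses CO2 to give 6. No free carboxylate is present during the organometallic step, and each neutral intermediate can be purified.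

Step 6 (decarboxylative Claisen fragment union). Enolate 15 may close onto its own methyl ester, or acylation at carbon may be slow with the long-chain imidazolide. The fallback sets out from acid 6 and comes back at keto ester 17. Acid 6 is condensed with Meldrum's acid 12 (N,N'-dicyclohexylcarbodiimide, DMAP, CH2Cl2, 0 °C to rt), an intermolecular Claisen-type acylation at the carbon of the cyclic malonate, to give 5-[(14S)-1-hydroxy-14-methylhexadecylidene]-2,2-dimethyl-1,3-dioxane-4,6-dione F4. Heating F4 with alcohol 11 in toluene at 90 °C releases [(14S)-14-methylhexadecanoyl]ketene F5, which the alcohol traps to give 17. Here the half-ester 13 is not needed, so the self-cyclization problem disappears.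

Step 7 (Dieckmann ring closure). The base may erode the C5 configuration of the acyclic ester before it cyclizes, or cleave the keto ester by retro-Claisen reaction; the optical purity of 18 should be checked at this point. The fallback sets out from hydroxy acid 10 and comes back at 18; it closes the ring under neutral conditions and attaches the acyl chain afterwards.
- Acid 10 is alkylated (allyl bromide, KHCO3, DMF, rt) to prop-2-en-1-yl (2S)-3-(benzyloxy)-2-hydroxypropanoate F6.
- F6 and Ph3P=C=C=O (THF, 60 °C) give the ester ylide prop-2-en-1-yl (2S)-3-(benzyloxy)-2-{[(triphenyl-λ5-phosphanylidene)acetyl]oxy}propanoate F7, which closes by intramolecular Wittig olefination of the ester carbonyl to (5S)-5-[(benzyloxy)methyl]-4-(prop-2-en-1-yloxy)furan-2(5H)-one F8.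
- Allyl transfer to morpholine (Pd(PPh3)4 cat., THF, rt) frees (5S)-5-[(benzyloxy)methyl]-4-hydroxyfuran-2(5H)-one F9.
- F9 and acid 6 (N,N'-dicyclohexylcarbodiimide, DMAP 1.3 equiv, CH2Cl2, rt) give the enol ester (2S)-2-[(benzyloxy)methyl]-5-oxo-2,5-dihydrofuran-3-yl (14S)-14-methylhexadecanoate F10, which rearranges in the same flask by DMAP-mediated 1,3-acyl shift from oxygen to C3 to give 18.

## Further compounds

F1 | step 2 | (S)-1-bromo-12-methyltetradecane | CC[C@H](C)CCCCCCCCCCCBr
F2 | step 2 | diethyl 2-[(12S)-12-methyltetradecyl]propanedioate | CC[C@H](C)CCCCCCCCCCCC(C(=O)OCC)C(=O)OCC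
F3 | step 2 | 2-[(12S)-12-methyltetradecyl]propanedioic acid | CC[C@H](C)CCCCCCCCCCCC(C(=O)O)C(=O)O
F4 | step 6 | 5-[(14S)-1-hydroxy-14-methylhexadecylidene]-2,2-dimethyl-1,3-dioxane-4,6-dione | CC[C@H](C)CCCCCCCCCCCCC(O)=C1C(=O)OC(C)(C)OC1=O
F5 | step 6 | [(14S)-14-methylhexadecanoyl]ketene | CC[C@H](C)CCCCCCCCCCCCC(=O)C=C=O
F6 | step 7 | prop-2-en-1-yl (2S)-3-(benzyloxy)-2-hydroxypropanoate | C=CCOC(=O)[C@H](COCc1ccccc1)O
F7 | step 7 | prop-2-en-1-yl (2S)-3-(benzyloxy)-2-{[(triphenyl-λ5-phosphanylidene)acetyl]oxy}propanoate | C=CCOC(=O)[C@H](COCc1ccccc1)OC(=O)C=P(c1ccccc1)(c1ccccc1)c1ccccc1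
F8 | step 7 | (5S)-5-[(benzyloxy)methyl]-4-(prop-2-en-1-yloxy)furan-2(5H)-one | C=CCOC1=CC(=O)O[C@H]1COCc2ccccc2
F9 | step 7 | (5S)-5-[(benzyloxy)methyl]-4-hydroxyfuran-2(5H)-one | OC1=CC(=O)O[C@H]1COCc2ccccc2
F10 | step 7 | (2S)-2-[(benzyloxy)methyl]-5-oxo-2,5-dihydrofuran-3-yl (14S)-14-methylhexadecanoate | CC[C@H](C)CCCCCCCCCCCCC(=O)OC1=CC(=O)O[C@H]1COCc2ccccc2
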